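Ring C is made first: its O1–C8a and C2–C3 bonds, with C2 as the only stereocentre, are those of an aldehyde/siloxydiene cycloadduct. One hetero-Diels–Alder reaction catalysed by the complex of (S)-BINOL with Ti(OiPr)4 therefore closes ring C and sets (S)-C2 while no ring A phenol exists to open it. The precursor is the ring B aldehyde, 3-hydroxy-4,5-dimethoxybenzaldehyde masked as a fluoride-labile silyl ether, plus 1-methoxy-3-(trimethylsilyloxy)butadiene. Ring A is then annulated across C4a=C8a by a Diels–Alder aromatisation of the C4a-sulfinyl enone with the bis(silyloxy)diene of methyl 2-geranylacetoacetate, which places geranyl at C6, para to O1.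

Key step: step 2

Conventions: flavanone numbering (O1, C2, C3, C4, C4a, C5–C8, C8a) is used for all intermediates; in the monocyclic pyranones C4a and C8a are the enone α- and β-carbons (pyranone C5 and C6). Ar = 3-(tert-butyldimethylsilyloxy)-4,5-dimethoxyphenyl; geranyl = (2E)-3,7-dimethylocta-2,6-dien-1-yl.

Assumption: (S)-BINOL/Ti(OiPr)4 is taken to deliver the diene to the Si face of an aryl aldehyde, as this catalyst family does in carbonyl allylation; if a first run shows the opposite sense, (R)-BINOL is used with nothing else changed.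

Remark on the protecting group: the ring B phenol is carried as a TBS ether, not an acetal. Fluoride release spares the geranyl alkenes, which acid would close onto the flanking ring A phenols, and a bulky silyl ether offers titanium no chelating site.

Remark on the C4a leaving group: it is a sulfoxide, not a halide. In the cis-fused cycloadduct the C8a–H is non-acidic and syn to the C4a substituent, so only a thermal syn-elimination can remove it.

Step 1
Reactants: 1 3-hydroxy-4,5-dimethoxybenzaldehyde
Product: 2 3-(tert-butyldimethylsilyloxy)-4,5-dimethoxybenzaldehyde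
Conditions: TBSCl, imidazole, DMF, rt
Reagents that add atoms: tert-butyldimethylsilyl chloride, CC(C)(C)[Si](C)(C)Cl
Why: Imidazole-mediated O-silylation of a phenol (silyl ether formation) is routine and leaves the aldehyde untouched.

Step 2
Reactants: 2 3-(tert-butyldimethylsilyloxy)-4,5-dimethoxybenzaldehyde; 3 (E)-1-methoxy-3-(trimethylsilyloxy)buta-1,3-diene
Product: 5 (S)-2-Ar-2,3-dihydro-4H-pyran-4-one, via silyl aldol adduct 4 (not isolated)
Conditions: (S)-BINOL (20 mol %), Ti(OiPr)4 (10 mol %), 4 Å MS, Et2O, −20 °C; then CF3CO2H, CH2Cl2, 0 °C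
Reagents that add atoms: none
Why: The complex of (S)-BINOL with Ti(OiPr)4 (tetravalent titanium) binds the aldehyde oxygen and the nucleophilic CH2 terminus of diene 3 adds to the carbonyl carbon (C2–C3), silyl transfer giving the open silyl aldol adduct 4; CF3CO2H then frees the C2 oxygen, which adds to the methoxy-bearing enone carbon and expels methanol (O1–C8a). The closest known reaction is the Ti/BINOL-catalysed formal hetero-Diels–Alder reaction (Mukaiyama aldol then cyclisation) of aryl aldehydes with 1-methoxy-3-silyloxybutadiene. Ring C closes in the 6-endo-trig mode, as an oxa-Michael addition–elimination on the β-methoxy enone. The C2 stereocentre is set in the C–C bond-forming step by the catalyst alone, the (S)-ligand being expected to direct the diene to the Si face of the aldehyde. The step needs enantiofacial selectivity and a single regiochemistry: the latter is fixed by the polarisation of the diene, the former is helped by an aldehyde with one carbonyl, no free hydroxyl and a bulky non-chelating silyl ether, so that its ring oxygens do not compete with the carbonyl for titanium. Since 5 has no phenol conjugated to the ketone, C2 cannot be eroded by chalcone-type ring opening.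

Step 3
Reactants: 5 (S)-2-Ar-2,3-dihydro-4H-pyran-4-one
Product: 7 (S)-2-Ar-5-(phenylthio)-2,3-dihydro-4H-pyran-4-one, via chloro adduct 6 (not isolated)
Conditions: PhSCl, CH2Cl2, −78 °C; then Et3N, −78 → 0 °C
Reagents that add atoms: benzenesulfenyl chloride, ClSc1ccccc1
Why: Electrophilic α-sulfenylation by sulfenyl chloride addition–elimination: PhSCl attacks the enol-ether carbon C4a to give chloro acetal 6, and Et3N removes the acidic C4a–H with loss of chloride, restoring the vinylogous ester without touching C2 or the aryl silyl ether.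

Step 4
Reactants: 7 (S)-2-Ar-5-(phenylthio)-2,3-dihydro-4H-pyran-4-one
Product: 8 (2S)-2-Ar-5-(phenylsulfinyl)-2,3-dihydro-4H-pyran-4-one (both epimers at sulfur)
Conditions: mCPBA (1.0 equiv), CH2Cl2, −78 → −40 °C
Reagents that add atoms: 3-chloroperoxybenzoic acid, OOC(=O)c1cccc(Cl)c1
Why: Sulfide-to-sulfoxide oxidation with one equivalent of peracid at low temperature is far faster than attack on the push–pull alkene or the arene, and the mixed configuration at sulfur is irrelevant because sulfur is expelled in step 8.

Step 5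
Reactants: 9 methyl acetoacetate; 10 geranyl bromide
Product: 11 methyl (4E)-2-acetyl-5,9-dimethyldeca-4,8-dienoate (methyl 2-geranylacetoacetate, racemic)
Conditions: NaH, THF, 0 °C; then 10, 0 °C → rt (9 in excess)
Reagents that add atoms: none
Why: Acetoacetic ester alkylation, an SN2 C-alkylation of the sodium enolate by the primary allylic bromide, keeps the (E)-alkene, and an excess of 9 limits dialkylation.

Step 6
Reactants: 11 methyl 2-geranylacetoacetate
Product: 12 methyl 2-geranyl-3-(trimethylsilyloxy)but-2-enoate (E/Z mixture)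
Conditions: TMSCl, Et3N, PhMe, rt
Reagents that add atoms: chlorotrimethylsilane, C[Si](C)(C)Cl
Why: O-silylation of the enolisable β-keto ester (silyl enol ether formation) is the standard first stage in making a 1,3-bis(silyloxy)diene.

Step 7
Reactants: 12 methyl 2-geranyl-3-(trimethylsilyloxy)but-2-enoate
Product: 13 2-geranyl-1-methoxy-1,3-bis(trimethylsilyloxy)buta-1,3-diene
Conditions: LiN(iPr)2, THF, −78 °C; then TMSCl, −78 °C → rt
Reagents that add atoms: chlorotrimethylsilane, C[Si](C)(C)Cl
Why: Kinetic γ-deprotonation of the methyl group of the vinylogous ester and O-silylation of the dienolate should give the Chan-type diene, which is used crude because it is moisture-sensitive.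

Step 8
Reactants: 8 (2S)-2-Ar-5-(phenylsulfinyl)-2,3-dihydro-4H-pyran-4-one; 13 2-geranyl-1-methoxy-1,3-bis(trimethylsilyloxy)buta-1,3-diene
Product: 16 (2S)-5,7-dihydroxy-2-(3-hydroxy-4,5-dimethoxyphenyl)-6-[(2E)-3,7-dimethylocta-2,6-dien-1-yl]-2,3-dihydro-4H-chromen-4-one (target), via cycloadduct 14 (not isolated), via bis-TMS flavanone 15 (not isolated)
Conditions: 13 (3 equiv), PhMe, 60 → 100 °C; then Bu4NF, AcOH, THF, 0 °C → rt
Reagents that add atoms: none
Why: In this Diels–Alder reaction of an α-sulfinyl enone (a masked cyclic ynone) with an electron-rich diene, the nucleophilic CH2 terminus should bond to the electrophilic C8a and the ketene-acetal carbon to C4a; the cis-fused adduct 14 then loses PhSOH by thermal syn-elimination (C8a–H is cis to sulfur) and methanol to aromatise to 15 with geranyl fixed at C6, and acetic-acid-buffered fluoride removes all three silyl groups without the base that would open the flavanone at C2 or the acid that would cyclise geranyl onto the phenols.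

Compound list
1 | 3-hydroxy-4,5-dimethoxybenzaldehyde | COc1cc(C=O)cc(O)c1OC | starting material
2 | 3-(tert-butyldimethylsilyloxy)-4,5-dimethoxybenzaldehyde | COc1cc(C=O)cc(O[Si](C)(C)C(C)(C)C)c1OC | intermediate
3 | (E)-1-methoxy-3-(trimethylsilyloxy)buta-1,3-diene | CO/C=C/C(=C)O[Si](C)(C)C | starting material
4 | (S,E)-5-Ar-1-methoxy-5-(trimethylsilyloxy)pent-1-en-3-one | CO/C=C/C(=O)C[C@H](O[Si](C)(C)C)c1cc(OC)c(OC)c(O[Si](C)(C)C(C)(C)C)c1 | intermediate (not isolated)
5 | (S)-2-Ar-2,3-dihydro-4H-pyran-4-one | COc1cc([C@@H]2CC(=O)C=CO2)cc(O[Si](C)(C)C(C)(C)C)c1OC | intermediate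
6 | (2S)-2-Ar-6-chloro-5-(phenylthio)tetrahydro-4H-pyran-4-one, C5/C6 diastereomers unassigned | COc1cc([C@@H]2CC(=O)C(Sc3ccccc3)C(Cl)O2)cc(O[Si](C)(C)C(C)(C)C)c1OC | intermediate (not isolated)
7 | (S)-2-Ar-5-(phenylthio)-2,3-dihydro-4H-pyran-4-one | COc1cc([C@@H]2CC(=O)C(Sc3ccccc3)=CO2)cc(O[Si](C)(C)C(C)(C)C)c1OC | intermediate
8 | (2S)-2-Ar-5-(phenylsulfinyl)-2,3-dihydro-4H-pyran-4-one, both epimers at sulfur | COc1cc([C@@H]2CC(=O)C(S(=O)c3ccccc3)=CO2)cc(O[Si](C)(C)C(C)(C)C)c1OC | intermediate
9 | methyl acetoacetate | COC(=O)CC(C)=O | starting material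
10 | geranyl bromide, (2E)-1-bromo-3,7-dimethylocta-2,6-diene | BrC/C=C(\C)CCC=C(C)C | starting material
11 | methyl (4E)-2-acetyl-5,9-dimethyldeca-4,8-dienoate, racemic | COC(=O)C(C/C=C(\C)CCC=C(C)C)C(C)=O | intermediate
12 | methyl 2-geranyl-3-(trimethylsilyloxy)but-2-enoate, E/Z mixture | COC(=O)C(C/C=C(\C)CCC=C(C)C)=C(C)O[Si](C)(C)C | intermediate
13 | 2-geranyl-1-methoxy-1,3-bis(trimethylsilyloxy)buta-1,3-diene | COC(O[Si](C)(C)C)=C(C/C=C(\C)CCC=C(C)C)C(=C)O[Si](C)(C)C | intermediate
14 | (2S)-2-Ar-6-geranyl-5-methoxy-4a-(phenylsulfinyl)-5,7-bis(trimethylsilyloxy)-2,3,4a,5,8,8a-hexahydro-4H-chromen-4-one, cis ring fusion, C4a/C5/C8a and sulfur unassigned | COc1cc([C@@H]2CC(=O)C3(S(=O)c4ccccc4)C(OC)(O[Si](C)(C)C)C(C/C=C(\C)CCC=C(C)C)=C(O[Si](C)(C)C)CC3O2)cc(O[Si](C)(C)C(C)(C)C)c1OC | intermediate (not isolated)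
15 | (2S)-2-Ar-6-geranyl-5,7-bis(trimethylsilyloxy)-2,3-dihydro-4H-chromen-4-one | COc1cc([C@@H]2CC(=O)c3c(cc(O[Si](C)(C)C)c(C/C=C(\C)CCC=C(C)C)c3O[Si](C)(C)C)O2)cc(O[Si](C)(C)C(C)(C)C)c1OC | intermediate (not isolated)
16 | (2S)-5,7-dihydroxy-2-(3-hydroxy-4,5-dimethoxyphenyl)-6-[(2E)-3,7-dimethylocta-2,6-dien-1-yl]-2,3-dihydro-4H-chromen-4-one | COc1cc([C@@H]2CC(=O)c3c(cc(O)c(C/C=C(\C)CCC=C(C)C)c3O)O2)cc(O)c1OC | target

Total steps: 8. Longest linear sequence: 5 steps (1, 2, 3, 4, 8); the diene branch (5, 6, 7) joins at step 8.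

Steps most likely to fail

1. Step 8. The push–pull alkene of 8 may react more slowly than the diene decomposes. The addition may also stop after the first bond (C8–C8a) through silyl transfer instead of closing onto C4a, and the sulfenic acid released may add to the geranyl alkenes. The fallback makes the two ring A bonds one after the other; it sets out from 8 and 13 and returns to the route at 16. A Mukaiyama–Michael addition of 13 to 8 (TMSOTf cat., CH2Cl2, −78 °C, bicarbonate work-up) should give the C8a-alkylated α-sulfinyl ketone F1. Warming F1 in toluene should expel PhSOH by syn-elimination and restore the enone as the 6-substituted dihydropyranone F2, which carries the β-keto ester chain on C8a. A biomimetic Claisen condensation of C4a onto the methyl ester (Mg(OMe)2, MeOH, rt, with C2 integrity monitored) should then close ring A to the TBS-protected flavanone F3. Bu4NF/AcOH would convert F3 into 16.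

2. Step 2. The electron-rich aldehyde, flanked by oxygen substituents, may turn over slowly on titanium, so that an unselective background addition lowers the enantiomeric purity. The fallback replaces catalyst control by reagent control; it sets out from 2 and returns at 5. The diisopinocampheylboron enolate of (E)-4-methoxybut-3-en-2-one (Ipc2BCl of the antipode that attacks the Si face, iPr2NEt, Et2O, −78 °C) should add to 2 to give the β-hydroxy enone F4. CF3CO2H would then cyclise F4 to 5 through the same C2–C3 and O1–C8a bonds.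

3. Step 3. The sulfenyl chloride may also attack the trialkoxy arene, or the chloro adduct may lose O1 by ring opening instead of eliminating HCl cleanly. The fallback installs sulfur by cross-coupling; it sets out from 5 and returns at 7. α-Iodination of the enone (I2, pyridine, CH2Cl2) should give the 5-iodo dihydropyranone F5. C–S coupling of F5 with PhSH (Pd2(dba)3, zerovalent palladium, Xantphos, iPr2NEt, dioxane, 80 °C) should then give 7.

Further compounds
F1 | step 8 | (2S)-2-Ar-6-[4-methoxy-3-geranyl-2,4-dioxobutyl]-5-(phenylsulfinyl)tetrahydro-4H-pyran-4-one, other centres unassigned | COc1cc([C@@H]2CC(=O)C(S(=O)c3ccccc3)C(CC(=O)C(C/C=C(\C)CCC=C(C)C)C(=O)OC)O2)cc(O[Si](C)(C)C(C)(C)C)c1OC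
F2 | step 8 | methyl 4-[(6S)-6-Ar-4-oxo-5,6-dihydro-4H-pyran-2-yl]-2-geranyl-3-oxobutanoate | COc1cc([C@@H]2CC(=O)C=C(CC(=O)C(C/C=C(\C)CCC=C(C)C)C(=O)OC)O2)cc(O[Si](C)(C)C(C)(C)C)c1OC
F3 | step 8 | (2S)-2-Ar-6-geranyl-5,7-dihydroxy-2,3-dihydro-4H-chromen-4-one | COc1cc([C@@H]2CC(=O)c3c(cc(O)c(C/C=C(\C)CCC=C(C)C)c3O)O2)cc(O[Si](C)(C)C(C)(C)C)c1OC
F4 | step 2 | (S,E)-5-Ar-5-hydroxy-1-methoxypent-1-en-3-one | CO/C=C/C(=O)C[C@H](O)c1cc(OC)c(OC)c(O[Si](C)(C)C(C)(C)C)c1
F5 | step 3 | (S)-2-Ar-5-iodo-2,3-dihydro-4H-pyran-4-one | COc1cc([C@@H]2CC(=O)C(I)=CO2)cc(O[Si](C)(C)C(C)(C)C)c1OC
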